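**Plan** (benzodioxane numbering: O1, C2 aryl, C3 methyl, O4, C4a, C5 OMe, C7 allyl, C8a)

- Retrosynthesis: the C2 configuration, the phenol pivalate and the C7–allyl bond (from C7–Cl) are dealt with last; the dioxane ring is then cut at O4–C4a and C3–H.
- Enabling feature: O4 lies between the methyl-bearing C3 and the arene carbon C4a next to C5–OMe, so it can be taken out of the C3–aryl bond of a 2-aryl-3-methyl-3-hydroperoxy-2,3-dihydrobenzofuran; the furan connectivity decides which catechol oxygen carries which carbon.
- The furan is cut at C3–C3a (Heck) and O1–C2 (allylic etherification), which leads back to an iodophenol and a cinnamyl carbonate.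
- Forward: aryl ether, furan ring by 5-exo Heck, Markovnikov hydroperoxide, enlargement of furan to dioxane by aryl shift with hydride capture, allylation, deprotection.
- Stereochemistry: C2 comes from the chiral iridium catalyst; C3 is set from C2 (hydride anti to the C2 aryl, 2,3-cis); C2 is finally inverted to the trans isomer by equilibration through a para-quinone methide, with C3 untouched.

Key step: step 11

Remark: hydride is assumed to enter the benzodioxinium ion anti to the C2 aryl, so the key step is aimed at the 2,3-cis compound, and the (Ra,R,R) ligand is assumed to give the (R)-ether as with simple cinnamyl carbonates (the mirror-image ligand would be taken if the sense proved opposite).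

**Route**

Step 1
Reactants: 1 3-chloro-5-methoxyphenol
Product: 2 1-chloro-3-methoxy-5-(methoxymethoxy)benzene
Conditions: MOMCl, i-Pr2NEt, CH2Cl2, 0 °C to rt
Reagents that add atoms: chloromethyl methyl ether, COCCl
Why: O-alkylation of the phenol (MOM protection) installs the stronger of the two oxygen directing groups needed for the metalation.

Step 2
Reactants: 2 1-chloro-3-methoxy-5-(methoxymethoxy)benzene
Product: 4 5-chloro-2-iodo-1-methoxy-3-(methoxymethoxy)benzene, via aryllithium 3 (not isolated)
Conditions: n-BuLi, Et2O, 0 °C; then I2, THF, −78 °C to rt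
Reagents that add atoms: iodine, II
Why: Directed ortho-metalation should take place at the carbon flanked by OMOM and OMe, where lithium is held by two oxygens (ether solvent favours coordination control over the sites next to chlorine), and iodine quenches the aryllithium.

Step 3
Reactants: 4 5-chloro-2-iodo-1-methoxy-3-(methoxymethoxy)benzene
Product: 5 5-chloro-2-iodo-3-methoxyphenol
Conditions: HCl (cat.), MeOH, 40 °C
Reagents that add atoms: none
Why: Acid-catalysed acetal exchange removes the MOM group under conditions mild enough to keep the aryl iodide.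

Step 4
Reactants: 6 syringaldehyde
Product: 7 4-formyl-2,6-dimethoxyphenyl pivalate
Conditions: PivCl, Et3N, DMAP (cat.), CH2Cl2, 0 °C to rt
Reagents that add atoms: pivaloyl chloride, CC(C)(C)C(Cl)=O
Why: DMAP-catalysed acylation gives a hindered aryl ester that should survive aryloxide, fluoride and aqueous phosphate later and that makes this ring a poor cation-stabilising group.

Step 5
Reactants: 7 4-formyl-2,6-dimethoxyphenyl pivalate
Product: 8 4-[(E)-3-oxoprop-1-enyl]-2,6-dimethoxyphenyl pivalate
Conditions: Ph3P=CHCHO, toluene, 80 °C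
Reagents that add atoms: (triphenylphosphoranylidene)acetaldehyde, O=CC=P(c1ccccc1)(c1ccccc1)c1ccccc1
Why: Wittig olefination with the stabilised formylmethylene ylide should give the (E)-enal in one two-carbon homologation.

Step 6
Reactants: 8 4-[(E)-3-oxoprop-1-enyl]-2,6-dimethoxyphenyl pivalate
Product: 9 4-[(E)-3-hydroxyprop-1-enyl]-2,6-dimethoxyphenyl pivalate
Conditions: NaBH4, MeOH/THF, −20 °C
Reagents that add atoms: none
Why: Borohydride 1,2-reduction of a cinnamaldehyde is fast at low temperature and should leave the hindered aryl pivalate intact.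

Step 7
Reactants: 9 4-[(E)-3-hydroxyprop-1-enyl]-2,6-dimethoxyphenyl pivalate
Product: 10 4-[(E)-3-(methoxycarbonyloxy)prop-1-enyl]-2,6-dimethoxyphenyl pivalate
Conditions: ClCO2Me, pyridine, CH2Cl2, 0 °C
Reagents that add atoms: methyl chloroformate, COC(Cl)=O
Why: O-acylation turns the allylic alcohol into the methyl carbonate, the standard leaving group for iridium-catalysed allylic substitution.

Step 8
Reactants: 5 5-chloro-2-iodo-3-methoxyphenol; 10 4-[(E)-3-(methoxycarbonyloxy)prop-1-enyl]-2,6-dimethoxyphenyl pivalate
Product: 12 4-[(1R)-1-(5-chloro-2-iodo-3-methoxyphenoxy)prop-2-enyl]-2,6-dimethoxyphenyl pivalate, via lithium aryloxide 11 (not isolated)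
Conditions: 5 (2 equiv), LiN(SiMe3)2 (1.5 equiv), THF; [Ir(cod)Cl]2 (2 mol%), (Ra,R,R)-O,O'-(1,1'-binaphthalene-2,2'-diyl) N,N-bis(1-phenylethyl)phosphoramidite (4 mol%, pre-activated with n-PrNH2), THF, rt to 40 °C
Reagents that add atoms: none
Why: Iridium-catalysed asymmetric allylic etherification: the aryloxide should attack the substituted terminus of the allyliridium complex to give the branched ether, the ligand fixing the face and hence the (R) centre that becomes C2; the surplus free phenol buffers the methoxide released from the carbonate.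

Step 9
Reactants: 12 4-[(1R)-1-(5-chloro-2-iodo-3-methoxyphenoxy)prop-2-enyl]-2,6-dimethoxyphenyl pivalate
Product: 13 4-[(2S)-6-chloro-4-methoxy-3-methylidene-2,3-dihydro-1-benzofuran-2-yl]-2,6-dimethoxyphenyl pivalate
Conditions: Pd(OAc)2 (10 mol%), PPh3 (20 mol%), Ag2CO3, MeCN, 60 °C; crude alkene filtered and used at once
Reagents that add atoms: none
Why: Intramolecular Mizoroki–Heck reaction (5-exo-trig) forms C3–C3a, and beta-hydride elimination can only use the C3 hydrogen, giving the exocyclic alkene; silver carbonate scavenges iodide and the palladium hydride so that the double bond should not move into the ring, and C2 is untouched (its descriptor changes to S only through the CIP ranking).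

Step 10
Reactants: 13 4-[(2S)-6-chloro-4-methoxy-3-methylidene-2,3-dihydro-1-benzofuran-2-yl]-2,6-dimethoxyphenyl pivalate
Product: 15 4-[(2S)-6-chloro-3-hydroperoxy-4-methoxy-3-methyl-2,3-dihydro-1-benzofuran-2-yl]-2,6-dimethoxyphenyl pivalate (both C3 epimers), via triethylsilyl peroxide 14 (not isolated)
Conditions: Co(acac)2 (10 mol%), Et3SiH, O2 (1 atm), EtOH, rt; then Bu4NF, AcOH, THF, 0 °C
Reagents that add atoms: dioxygen, O=O
Why: Mukaiyama–Isayama hydroperoxidation: hydrogen-atom transfer from a cobalt hydride to the CH2 terminus gives the tertiary benzylic C3 radical, which traps O2 (Markovnikov), and buffered fluoride frees the hydroperoxide; the C3 epimer mixture is of no consequence because C3 becomes planar in the next step.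

Step 11
Reactants: 15 4-[(2S)-6-chloro-3-hydroperoxy-4-methoxy-3-methyl-2,3-dihydro-1-benzofuran-2-yl]-2,6-dimethoxyphenyl pivalate
Product: 17 4-[(2S,3R)-7-chloro-5-methoxy-3-methyl-2,3-dihydro-1,4-benzodioxin-2-yl]-2,6-dimethoxyphenyl pivalate (2,3-cis), via benzodioxinium ion 16 (not isolated)
Conditions: Et3SiH (5 equiv), BF3·OEt2 (20 mol%), CH2Cl2, −78 to −30 °C, slow addition of 15
Reagents that add atoms: none
Why: Proposed new method: the acid activates the distal peroxide oxygen and O–O heterolysis is concerted with a 1,2-shift of arene carbon C3a (ortho to both OMe and O1, hence the best migrating group) from C3 to the proximal oxygen, so that water leaves and the C4a–O4 bond forms; the closest known reactions are the Hock (Criegee-type) rearrangement of tertiary benzylic hydroperoxides and the Et3SiH reduction of cyclic oxocarbenium ions as in lactol deoxygenation, whose union as a ring enlargement has not been described. The dioxane ring closes by this migration (enlargement of the furan by one oxygen), not by cyclisation of an open chain, and gives the 3-methylbenzodioxinium ion 16. In 16 the C2 aryl should sit pseudoaxial to avoid A(1,2) strain with the C3 methyl, and Et3SiH should deliver hydride to C3 anti to it, which sets C3 as R and gives the 2,3-cis compound. The step needs aryl migration in preference to migration of C2 or methyl, O–O in preference to C3–O heterolysis, and hydride capture before 16 loses the C2 proton. The pivalate makes the C2 aryl a poor donor (low migratory aptitude of C2, no ionisation at C2), and slow addition of 15 to excess silane and catalytic acid at low temperature without base keeps 16 short-lived.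

Step 12
Reactants: 17 4-[(2S,3R)-7-chloro-5-methoxy-3-methyl-2,3-dihydro-1,4-benzodioxin-2-yl]-2,6-dimethoxyphenyl pivalate; 18 allylboronic acid pinacol ester
Product: 19 4-[(2S,3R)-5-methoxy-3-methyl-7-(prop-2-enyl)-2,3-dihydro-1,4-benzodioxin-2-yl]-2,6-dimethoxyphenyl pivalate
Conditions: Pd(OAc)2 (5 mol%), 2-dicyclohexylphosphino-2',4',6'-triisopropylbiphenyl (10 mol%), K3PO4, THF/H2O, 70 °C
Reagents that add atoms: none
Why: Suzuki–Miyaura allylation, in which the bulky electron-rich biarylphosphine enables oxidative addition into the electron-rich aryl chloride; the hindered pivalate should tolerate aqueous phosphate.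

Step 13
Reactants: 19 4-[(2S,3R)-5-methoxy-3-methyl-7-(prop-2-enyl)-2,3-dihydro-1,4-benzodioxin-2-yl]-2,6-dimethoxyphenyl pivalate
Product: 21 4-[(2R,3R)-5-methoxy-3-methyl-7-(prop-2-enyl)-2,3-dihydro-1,4-benzodioxin-2-yl]-2,6-dimethoxyphenol (target; 2,3-trans), via cis-phenol 20 (not isolated)
Conditions: K2CO3, MeOH, 55 °C; then solvent exchange to DMF, 80 °C; AcOH quench
Reagents that add atoms: none
Why: Methanolysis of the aryl ester frees the para-phenoxide, which reversibly expels the O1 aryloxide to a para-quinone methide and re-closes by oxa-Michael addition (the known base-induced equilibration of phenolic alpha-aryl ethers); this should move C2 to the more stable trans isomer while C3 keeps its bond to O4, and the minor cis isomer is separated and resubjected.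

**Compound list**

1 | 3-chloro-5-methoxyphenol | COc1cc(O)cc(Cl)c1 | starting material
2 | 1-chloro-3-methoxy-5-(methoxymethoxy)benzene | COCOc1cc(OC)cc(Cl)c1 | intermediate
3 | [4-chloro-2-methoxy-6-(methoxymethoxy)phenyl]lithium | [Li]c1c(OC)cc(Cl)cc1OCOC | intermediate (not isolated)
4 | 5-chloro-2-iodo-1-methoxy-3-(methoxymethoxy)benzene | COCOc1cc(Cl)cc(OC)c1I | intermediate
5 | 5-chloro-2-iodo-3-methoxyphenol | Oc1cc(Cl)cc(OC)c1I | intermediate
6 | syringaldehyde (4-hydroxy-3,5-dimethoxybenzaldehyde) | COc1cc(C=O)cc(OC)c1O | starting material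
7 | 4-formyl-2,6-dimethoxyphenyl pivalate | COc1cc(C=O)cc(OC)c1OC(=O)C(C)(C)C | intermediate
8 | 4-[(E)-3-oxoprop-1-enyl]-2,6-dimethoxyphenyl pivalate | COc1cc(/C=C/C=O)cc(OC)c1OC(=O)C(C)(C)C | intermediate
9 | 4-[(E)-3-hydroxyprop-1-enyl]-2,6-dimethoxyphenyl pivalate | COc1cc(/C=C/CO)cc(OC)c1OC(=O)C(C)(C)C | intermediate
10 | 4-[(E)-3-(methoxycarbonyloxy)prop-1-enyl]-2,6-dimethoxyphenyl pivalate | COC(=O)OC/C=C/c1cc(OC)c(OC(=O)C(C)(C)C)c(OC)c1 | intermediate
11 | lithium 5-chloro-2-iodo-3-methoxyphenoxide | [Li+].[O-]c1cc(Cl)cc(OC)c1I | intermediate (not isolated)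
12 | 4-[(1R)-1-(5-chloro-2-iodo-3-methoxyphenoxy)prop-2-enyl]-2,6-dimethoxyphenyl pivalate | Clc1cc(OC)c(I)c(c1)O[C@@H](c1cc(OC)c(OC(=O)C(C)(C)C)c(OC)c1)C=C | intermediate
13 | 4-[(2S)-6-chloro-4-methoxy-3-methylidene-2,3-dihydro-1-benzofuran-2-yl]-2,6-dimethoxyphenyl pivalate | Clc1cc(OC)c2c(c1)O[C@@H](c1cc(OC)c(OC(=O)C(C)(C)C)c(OC)c1)C2=C | intermediate
14 | 4-[(2S)-6-chloro-4-methoxy-3-methyl-3-(triethylsilylperoxy)-2,3-dihydro-1-benzofuran-2-yl]-2,6-dimethoxyphenyl pivalate (C3 epimers) | Clc1cc(OC)c2c(c1)O[C@@H](c1cc(OC)c(OC(=O)C(C)(C)C)c(OC)c1)C2(C)OO[Si](CC)(CC)CC | intermediate (not isolated)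
15 | 4-[(2S)-6-chloro-3-hydroperoxy-4-methoxy-3-methyl-2,3-dihydro-1-benzofuran-2-yl]-2,6-dimethoxyphenyl pivalate (C3 epimers) | Clc1cc(OC)c2c(c1)O[C@@H](c1cc(OC)c(OC(=O)C(C)(C)C)c(OC)c1)C2(C)OO | intermediate (key-step precursor)
16 | (2S)-7-chloro-5-methoxy-3-methyl-2-(3,5-dimethoxy-4-pivaloyloxyphenyl)-2H-1,4-benzodioxin-4-ium | Clc1cc(OC)c2c(c1)O[C@@H](c1cc(OC)c(OC(=O)C(C)(C)C)c(OC)c1)C(C)=[O+]2 | intermediate (not isolated)
17 | 4-[(2S,3R)-7-chloro-5-methoxy-3-methyl-2,3-dihydro-1,4-benzodioxin-2-yl]-2,6-dimethoxyphenyl pivalate (cis) | Clc1cc(OC)c2c(c1)O[C@@H](c1cc(OC)c(OC(=O)C(C)(C)C)c(OC)c1)[C@@H](C)O2 | intermediate (key-step product)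
18 | allylboronic acid pinacol ester | C=CCB1OC(C)(C)C(C)(C)O1 | starting material
19 | 4-[(2S,3R)-5-methoxy-3-methyl-7-(prop-2-enyl)-2,3-dihydro-1,4-benzodioxin-2-yl]-2,6-dimethoxyphenyl pivalate (cis) | C=CCc1cc(OC)c2c(c1)O[C@@H](c1cc(OC)c(OC(=O)C(C)(C)C)c(OC)c1)[C@@H](C)O2 | intermediate
20 | 4-[(2S,3R)-5-methoxy-3-methyl-7-(prop-2-enyl)-2,3-dihydro-1,4-benzodioxin-2-yl]-2,6-dimethoxyphenol (cis) | C=CCc1cc(OC)c2c(c1)O[C@@H](c1cc(OC)c(O)c(OC)c1)[C@@H](C)O2 | intermediate (not isolated)
21 | 4-[(2R,3R)-5-methoxy-3-methyl-7-(prop-2-enyl)-2,3-dihydro-1,4-benzodioxin-2-yl]-2,6-dimethoxyphenol (trans) | C=CCc1cc(OC)c2c(c1)O[C@H](c1cc(OC)c(O)c(OC)c1)[C@@H](C)O2 | target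

**Count and risks**

Total: 13 steps. Longest linear sequence: 10 steps (steps 4–13, from syringaldehyde); steps 1–3 form the second branch.

Steps most likely to fail:

Step 11 (new method). The hydroperoxide may ionise at C3–O instead of O–O, followed by silane reduction or aromatisation to the benzofuran. C2 may migrate in place of the arene. The cation may shed the C2 proton and so lose the C2 configuration. Facial selectivity of hydride delivery may be poor. The fallback uses known reactions and sets out from 15. The Hock rearrangement is run alone under classical aqueous conditions (catalytic HClO4, MeCN/H2O, 0 °C), where water captures the cation at once and gives the cyclic hemiketal F1, in equilibrium with its open keto-phenol form. The ketone form is reduced under Felkin–Anh control with LiBH(s-Bu)3 (THF, −78 °C) to the syn alcohol F2, the diastereomers being separable. Intramolecular Mitsunobu etherification (PPh3, DIAD, THF) then closes O4–C3 with inversion and comes back to the route at 17.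

Step 9. The exocyclic alkene may isomerise into the ring through re-addition of palladium hydride, which would give the achiral 3-methylbenzofuran. Zerovalent palladium may also ionise the allylic aryl ether, with erosion of enantiopurity. The fallback sets out from 7 and 5. HC≡CMgBr adds to 7 (THF, −78 °C) to give the racemic propargylic alcohol F3, which is acetylated (Ac2O, pyridine) to the acetate F4. Copper-catalysed enantioselective propargylic etherification with 5 (CuOTf·0.5C6H6, chiral pybox ligand, i-Pr2NEt, MeOH, −20 °C) gives the (R)-propargyl aryl ether F5. Tin hydride radical cyclisation (Bu3SnH, AIBN, benzene, 80 °C; aryl radical, 5-exo-dig) then forms the same exocyclic alkene under neutral conditions free of palladium hydride and rejoins the route at 13. This path also replaces steps 5–8.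

Step 13. The equilibrium may be slow or not far enough on the trans side. Material may be lost from the quinone methide by tautomerisation to an enol ether or capture by methanol. The allyl double bond may migrate on prolonged heating with base, and the last of the cis isomer may be hard to remove. The fallback sets out from 17. The equilibration is moved before the allylation (K2CO3, MeOH, then DMF, 80 °C) to give the trans chlorophenol F6, which has no allyl group and can be purified by crystallisation with recycling of the cis isomer. Re-pivaloylation (PivCl, Et3N, DMAP) gives the trans chloro pivalate F7, and Suzuki allylation as in step 12 gives the trans allyl pivalate F8. The ester is finally cleaved reductively with i-Bu2AlH (CH2Cl2, −78 °C), where no phenoxide-driven ring opening should occur, to arrive at 21.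

**Further compounds**

F1 | step 11 | 4-[(2S)-7-chloro-3-hydroxy-5-methoxy-3-methyl-2,3-dihydro-1,4-benzodioxin-2-yl]-2,6-dimethoxyphenyl pivalate (cyclic hemiketal, C3 epimers) | Clc1cc(OC)c2c(c1)O[C@@H](c1cc(OC)c(OC(=O)C(C)(C)C)c(OC)c1)C(C)(O)O2
F2 | step 11 | 4-[(1S,2S)-1-(5-chloro-2-hydroxy-3-methoxyphenoxy)-2-hydroxypropyl]-2,6-dimethoxyphenyl pivalate | Clc1cc(OC)c(O)c(c1)O[C@@H](c1cc(OC)c(OC(=O)C(C)(C)C)c(OC)c1)[C@H](C)O
F3 | step 9 | 4-(1-hydroxyprop-2-ynyl)-2,6-dimethoxyphenyl pivalate (racemic) | C#CC(O)c1cc(OC)c(OC(=O)C(C)(C)C)c(OC)c1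
F4 | step 9 | 4-(1-acetoxyprop-2-ynyl)-2,6-dimethoxyphenyl pivalate (racemic) | C#CC(OC(C)=O)c1cc(OC)c(OC(=O)C(C)(C)C)c(OC)c1
F5 | step 9 | 4-[(1R)-1-(5-chloro-2-iodo-3-methoxyphenoxy)prop-2-ynyl]-2,6-dimethoxyphenyl pivalate | Clc1cc(OC)c(I)c(c1)O[C@@H](c1cc(OC)c(OC(=O)C(C)(C)C)c(OC)c1)C#C
F6 | step 13 | 4-[(2R,3R)-7-chloro-5-methoxy-3-methyl-2,3-dihydro-1,4-benzodioxin-2-yl]-2,6-dimethoxyphenol | Clc1cc(OC)c2c(c1)O[C@H](c1cc(OC)c(O)c(OC)c1)[C@@H](C)O2
F7 | step 13 | 4-[(2R,3R)-7-chloro-5-methoxy-3-methyl-2,3-dihydro-1,4-benzodioxin-2-yl]-2,6-dimethoxyphenyl pivalate | Clc1cc(OC)c2c(c1)O[C@H](c1cc(OC)c(OC(=O)C(C)(C)C)c(OC)c1)[C@@H](C)O2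
F8 | step 13 | 4-[(2R,3R)-5-methoxy-3-methyl-7-(prop-2-enyl)-2,3-dihydro-1,4-benzodioxin-2-yl]-2,6-dimethoxyphenyl pivalate | C=CCc1cc(OC)c2c(c1)O[C@H](c1cc(OC)c(OC(=O)C(C)(C)C)c(OC)c1)[C@@H](C)O2
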